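**Retrosynthetic overview**
- **Feature.** Unprimed atoms are indole A (N1-linked 2,3,5-tribromoindole); primed atoms are indole B (2',4',5'-tribromo-1H-indole). The N1'–C7a' bond joins the nitrogen on C2' to an ortho carbon of the benzo ring. Read as a 2,3-dibromophenyl group on C3', that ring carries Br at one ortho carbon (the future C4') and a single ortho C–H (C7a'), so N–H/C–H amination has only one C–H site in it.
- **Disconnections.** C2'–Br comes from C2'–CO2H by bromodecarboxylation (last step). N1'–C7a' comes from anodic dehydrogenative amination of a tetrasubstituted 2-(Boc-amino)acrylate. C3'–N1 comes from conjugate addition of 5-bromoindole to an N-Boc-N-tosyl dehydroamino ester with loss of sulfinate. C2'=C3' comes from a glycinate aldol on 2,3-dibromobenzaldehyde followed by elimination.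
- **Ring order.** Indole A is bought as 5-bromoindole, and the pyrrole ring of indole B is the only ring formed. The C3 and C2 bromines of indole A are installed before the electrolysis, because a free C2 and an electron-rich pyrrole ring would otherwise compete for the nitrogen radical and for the anode.

Key step: step 5

Assumption 1: the target SMILES fixes no configuration at the hindered C3'–N1 axis, so the racemic mixture of atropisomers is taken as the target.
Assumption 2: the tetrasubstituted enamides are drawn as E isomers (NHBoc cis to the aryl ring), the geometry that can close. Any Z isomer is carried along, since base interconverts the two through the 1-azaallyl anion.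

Step 1
Reactants: 1 2,3-dibromobenzaldehyde; 2 methyl N-tosylglycinate
Product: 3 methyl 3-(2,3-dibromophenyl)-3-hydroxy-2-[(4-methylphenyl)sulfonylamino]propanoate (racemic syn/anti mixture)
Conditions: 2 (1.1 equiv), LiN(i-Pr)2 (2.2 equiv), THF, −78 °C; then 1, −78 °C; AcOH quench
Reagents that add atoms: none
Why: Aldol addition of the N,C-dilithiated sulfonamido ester to a non-enolisable, activated aldehyde is fast at −78 °C, amide bases do not exchange aryl bromides, and the two new stereocentres need no control because both are erased in step 2.

Step 2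
Reactants: 3 methyl 3-(2,3-dibromophenyl)-3-hydroxy-2-[(4-methylphenyl)sulfonylamino]propanoate
Product: 5 methyl (Z)-2-[N-(tert-butoxycarbonyl)-N-tosylamino]-3-(2,3-dibromophenyl)acrylate, via bis-Boc carbonate 4 (not isolated)
Conditions: Boc2O (2.5 equiv), DMAP (0.1 equiv), MeCN, rt; then N,N,N',N'-tetramethylguanidine (0.2 equiv), rt
Reagents that add atoms: di-tert-butyl dicarbonate, CC(C)(C)OC(=O)OC(=O)OC(C)(C)C
Why: DMAP-catalysed Boc transfer acylates both the sulfonamide N–H and the benzylic O–H, and the guanidine base then removes the now very acidic α-proton and expels tert-butyl carbonate (E1cB β-elimination) to give the thermodynamically preferred Z alkene with the aryl group trans to the ester.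

Step 3
Reactants: 5 methyl (Z)-2-[N-(tert-butoxycarbonyl)-N-tosylamino]-3-(2,3-dibromophenyl)acrylate; 6 5-bromoindole
Product: 8 methyl (E)-3-(5-bromoindol-1-yl)-2-(tert-butoxycarbonylamino)-3-(2,3-dibromophenyl)acrylate, via N-Boc imino ester 7 (not isolated)
Conditions: 6 (1.2 equiv), Cs2CO3 (1.5 equiv), DMF, rt to 40 °C
Reagents that add atoms: none
Why: Aza-Michael addition of the caesium indolide through N1 to an acceptor whose nitrogen is non-donating and has no N–H gives an ester enolate that expels 4-methylbenzenesulfinate from nitrogen, and imine 7 tautomerises to the enamide (E expected, indolyl beside the ester); this known addition–elimination of N-heterocycles on N-tosyl-N-Boc dehydroamino esters attacks a trisubstituted carbon and avoids a β-bromo N–H enamide, which base would close to an oxazole.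

Step 4
Reactants: 8 methyl (E)-3-(5-bromoindol-1-yl)-2-(tert-butoxycarbonylamino)-3-(2,3-dibromophenyl)acrylate
Product: 10 methyl (E)-2-(tert-butoxycarbonylamino)-3-(2,3-dibromophenyl)-3-(2,3,5-tribromoindol-1-yl)acrylate, via 3-bromoindolyl enamide 9 (not isolated)
Conditions: NBS (2.1 equiv), DMF, 0 °C to rt, dark; aq Na2S2O3
Reagents that add atoms: N-bromosuccinimide, O=C1CCC(=O)N1Br
Why: Electrophilic aromatic bromination with NBS takes C3 and then C2 of the pyrrole ring of indole A, the most nucleophilic carbons present, whereas the fully substituted enamide has no vinylic hydrogen to lose and returns any bromine it picks up on reductive work-up.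

Step 5
Reactants: 10 methyl (E)-2-(tert-butoxycarbonylamino)-3-(2,3-dibromophenyl)-3-(2,3,5-tribromoindol-1-yl)acrylate
Product: 12 methyl 4,5-dibromo-3-(2,3,5-tribromoindol-1-yl)-1H-indole-2-carboxylate, via N-Boc indole 11 (not isolated)
Conditions: undivided cell, graphite anode, Pt cathode, constant current (5 mA, about 2.5 F/mol), Fe(C5H5)2 (10 mol%), Na2CO3 (1 equiv), n-Bu4NBF4 (0.1 M), MeOH/THF 1:4, 60 °C; then current off, 60 °C until the N-Boc group is methanolysed
Reagents that add atoms: none
Why: Proposed new method: methoxide made at the cathode (buffered by Na2CO3) removes the carbamate N–H of 10, and the trivalent-iron cation [Fe(C5H5)2]+, regenerated at the anode near +0.4 V against SCE, takes one electron from the anion to give a carbamate-type amidyl radical whose spin is shared by N1' and C3' (a 1-azaallyl radical, so rotation about C2'–C3' is eased and E and Z material converge). N1' bonds to the one hydrogen-bearing ortho carbon of the dibromophenyl ring in a five-membered closure over N1'–C2'–C3'–C3a'–C7a', formally 5-endo-trig at the C3a'=C7a' bond and in character a five-centre electrocyclic closure (the same atoms join if a second electron leaves first and the 1-azapentadienyl cation closes), and loss of the second electron and of the C7a' proton restores the arene in 11 while two protons leave as H2 at the cathode. The activated N-Boc group of 11, flanked by the ester, does not withstand warm methanolic base and is removed on purpose in the same pot to give 12. The closest known reactions are anodic amidyl N–H/C–H cyclisations onto arenes (carbazoles, phenanthridinones, fused benzimidazoles), mediator-based amidyl generation from anilide-type carbamates, and the Pd(OAc)2-promoted C–H amination of 2-acylamino-3-arylacrylates to indole-2-carboxylates; an anodic closure of an enamide nitrogen onto its β-aryl group has not been shown. No stereocentre is formed; site selectivity is needed against closure on indole A (C2, five-membered; C7, six-membered) and against ipso attack at the bromine-bearing ortho carbon (the future C4'), and it rests on the C2 and C3 bromines, which block and deactivate the pyrrole ring of indole A and hold it perpendicular to the enamide plane (its orientation in the product), and on the lower hindrance and higher electron density of the C–H carbon compared with the C–Br carbon. Chemoselective oxidation rests on the mediator working far below the potentials of the brominated arenes and of the neutral enamide, and the C–Br bonds are spared because proton reduction on Pt needs a much less negative potential than aryl bromide reduction.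

Step 6
Reactants: 12 methyl 4,5-dibromo-3-(2,3,5-tribromoindol-1-yl)-1H-indole-2-carboxylate
Product: 13 4,5-dibromo-3-(2,3,5-tribromoindol-1-yl)-1H-indole-2-carboxylic acid
Conditions: LiOH (5 equiv), THF/MeOH/H2O 3:1:1, 45 °C; then 1 M HCl to pH 3
Reagents that add atoms: lithium hydroxide, [Li+].[OH-]
Why: Saponification of an indole-2-carboxylate with LiOH is routine, and aryl and 2-bromoindole C–Br bonds that lack an activating acceptor are inert to hydroxide at this temperature.

Step 7
Reactants: 13 4,5-dibromo-3-(2,3,5-tribromoindol-1-yl)-1H-indole-2-carboxylic acid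
Product: 14 rivularin A, 2,3,5-tribromo-1-(2,4,5-tribromo-1H-indol-3-yl)indole
Conditions: NBS (1.05 equiv), LiOAc (0.1 equiv), DMF, 0 °C to rt, dark
Reagents that add atoms: N-bromosuccinimide, O=C1CCC(=O)N1Br
Why: In this ionic, Hunsdiecker-type bromodecarboxylation, electrophilic bromine attacks the carboxyl-bearing C2' of the N–H indole, the only pyrrole carbon still open to substitution, and the ipso σ-complex loses CO2 instead of a proton, as known for pyrrole- and indole-2-carboxylic acids.

**Compound list**
1 | 2,3-dibromobenzaldehyde | O=Cc1cccc(Br)c1Br | starting material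
2 | methyl N-tosylglycinate | COC(=O)CNS(=O)(=O)c1ccc(C)cc1 | starting material
3 | methyl 3-(2,3-dibromophenyl)-3-hydroxy-2-[(4-methylphenyl)sulfonylamino]propanoate (racemic syn/anti mixture) | COC(=O)C(NS(=O)(=O)c1ccc(C)cc1)C(O)c1cccc(Br)c1Br | intermediate
4 | methyl 2-[N-(tert-butoxycarbonyl)-N-tosylamino]-3-(tert-butoxycarbonyloxy)-3-(2,3-dibromophenyl)propanoate (racemic diastereomer mixture, not isolated) | COC(=O)C(N(C(=O)OC(C)(C)C)S(=O)(=O)c1ccc(C)cc1)C(OC(=O)OC(C)(C)C)c1cccc(Br)c1Br | intermediate
5 | methyl (Z)-2-[N-(tert-butoxycarbonyl)-N-tosylamino]-3-(2,3-dibromophenyl)acrylate | COC(=O)/C(=C/c1cccc(Br)c1Br)N(C(=O)OC(C)(C)C)S(=O)(=O)c1ccc(C)cc1 | intermediate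
6 | 5-bromoindole | Brc1ccc2[nH]ccc2c1 | starting material
7 | methyl 3-(5-bromoindol-1-yl)-2-(tert-butoxycarbonylimino)-3-(2,3-dibromophenyl)propanoate (racemic, not isolated) | COC(=O)C(=NC(=O)OC(C)(C)C)C(c1cccc(Br)c1Br)n1ccc2cc(Br)ccc21 | intermediate
8 | methyl (E)-3-(5-bromoindol-1-yl)-2-(tert-butoxycarbonylamino)-3-(2,3-dibromophenyl)acrylate | COC(=O)/C(NC(=O)OC(C)(C)C)=C(/c1cccc(Br)c1Br)n1ccc2cc(Br)ccc21 | intermediate
9 | methyl (E)-2-(tert-butoxycarbonylamino)-3-(3,5-dibromoindol-1-yl)-3-(2,3-dibromophenyl)acrylate (not isolated) | COC(=O)/C(NC(=O)OC(C)(C)C)=C(/c1cccc(Br)c1Br)n1cc(Br)c2cc(Br)ccc21 | intermediate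
10 | methyl (E)-2-(tert-butoxycarbonylamino)-3-(2,3-dibromophenyl)-3-(2,3,5-tribromoindol-1-yl)acrylate | COC(=O)/C(NC(=O)OC(C)(C)C)=C(/c1cccc(Br)c1Br)n1c(Br)c(Br)c2cc(Br)ccc21 | intermediate
11 | 1-tert-butyl 2-methyl 4,5-dibromo-3-(2,3,5-tribromoindol-1-yl)indole-1,2-dicarboxylate (not isolated) | COC(=O)c1n(C(=O)OC(C)(C)C)c2ccc(Br)c(Br)c2c1-n1c(Br)c(Br)c2cc(Br)ccc21 | intermediate
12 | methyl 4,5-dibromo-3-(2,3,5-tribromoindol-1-yl)-1H-indole-2-carboxylate | COC(=O)c1[nH]c2ccc(Br)c(Br)c2c1-n1c(Br)c(Br)c2cc(Br)ccc21 | intermediate
13 | 4,5-dibromo-3-(2,3,5-tribromoindol-1-yl)-1H-indole-2-carboxylic acid | OC(=O)c1[nH]c2ccc(Br)c(Br)c2c1-n1c(Br)c(Br)c2cc(Br)ccc21 | intermediate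
14 | rivularin A (racemic about the C3'–N1 axis) | Brc1ccc2c(c1)c(Br)c(Br)n2-c1c(Br)[nH]c2ccc(Br)c(Br)c12 | target

Total step count: 7
Longest linear sequence: 7 steps (1 to 14)

**Steps most likely to fail**

**Step 5 (proposed new method).**
- The strongly delocalised radical may be oxidised further and captured by methanol at C3' before the ring closes.
- Closure may go to indole A, or to the bromine-bearing ortho carbon with loss of bromine.
- Methoxide may expel indole A from C3' by addition–elimination.
- The mediator may be too weak an oxidant for this stabilised anion.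

The fallback uses known chemistry only: a nitrene closes indole B first and indole A is attached afterwards. It sets out from 1 and 6. Condensation of 1 with methyl azidoacetate (NaOMe, MeOH, −10 °C) should give methyl (Z)-2-azido-3-(2,3-dibromophenyl)acrylate F1. Thermolysis of this azide in refluxing xylene (Hemetsberger–Knittel indole synthesis) forms N1'–C7a' at the same single free ortho carbon and gives methyl 4,5-dibromo-1H-indole-2-carboxylate F2. Iodination at C3' (NIS, DMF, rt) gives methyl 4,5-dibromo-3-iodo-1H-indole-2-carboxylate F3. N-protection (NaH, SEMCl, DMF, 0 °C) gives methyl 4,5-dibromo-3-iodo-1-{[2-(trimethylsilyl)ethoxy]methyl}indole-2-carboxylate F4. A copper-catalysed Ullmann–Goldberg N-arylation of 6 follows (CuI, trans-N,N'-dimethylcyclohexane-1,2-diamine, K3PO4, toluene, 110 °C). In it the C–I bond reacts ahead of the C–Br bonds, which should give methyl 4,5-dibromo-3-(5-bromoindol-1-yl)-1-{[2-(trimethylsilyl)ethoxy]methyl}indole-2-carboxylate F5. NBS (2.1 equiv, DMF) as in step 4 gives methyl 4,5-dibromo-3-(2,3,5-tribromoindol-1-yl)-1-{[2-(trimethylsilyl)ethoxy]methyl}indole-2-carboxylate F6. Fluoride (n-Bu4NF, THF, reflux) then removes the SEM group, and the material comes back to the route at 12.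

**Step 3.** Conjugate addition to the hindered β-aryl acceptor may be reversible and slower than transfer of the Boc group from the sulfonimide nitrogen to the indolide. The fallback replaces the azole anion by a neutral, more nucleophilic sp3 amine and restores the aromatic ring afterwards. It sets out from 5. Commercial 5-bromoindoline (i-Pr2NEt, MeCN, 40 °C, then N,N,N',N'-tetramethylguanidine to drive sulfinate loss) should give methyl (E)-3-(5-bromoindolin-1-yl)-2-(tert-butoxycarbonylamino)-3-(2,3-dibromophenyl)acrylate F7. Dehydrogenation of the indoline ring with DDQ (toluene, rt) then brings the material back to the route at 8.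

**Step 7.** Ipso attack at C2' of the electron-poor indole B may be slower than N-bromination or than attack on the benzo positions, so that the carboxyl group is retained or bromine enters elsewhere. The fallback separates loss of CO2 from bromination. It sets out from 13. Silver-catalysed protodecarboxylation (Ag2CO3 0.1 equiv, AcOH 0.05 equiv, DMSO, 120 °C) should give 4,5-dibromo-3-(2,3,5-tribromoindol-1-yl)-1H-indole F8. Ordinary electrophilic bromination of its only free pyrrole C–H (NBS 1.0 equiv, THF, −78 to 0 °C) comes back to the route at 14.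

**Further compounds**
F1 | step 5 | methyl (Z)-2-azido-3-(2,3-dibromophenyl)acrylate | COC(=O)/C(N=[N+]=[N-])=C/c1cccc(Br)c1Br
F2 | step 5 | methyl 4,5-dibromo-1H-indole-2-carboxylate | COC(=O)c1cc2c(Br)c(Br)ccc2[nH]1
F3 | step 5 | methyl 4,5-dibromo-3-iodo-1H-indole-2-carboxylate | COC(=O)c1[nH]c2ccc(Br)c(Br)c2c1I
F4 | step 5 | methyl 4,5-dibromo-3-iodo-1-{[2-(trimethylsilyl)ethoxy]methyl}indole-2-carboxylate | COC(=O)c1n(COCC[Si](C)(C)C)c2ccc(Br)c(Br)c2c1I
F5 | step 5 | methyl 4,5-dibromo-3-(5-bromoindol-1-yl)-1-{[2-(trimethylsilyl)ethoxy]methyl}indole-2-carboxylate | COC(=O)c1n(COCC[Si](C)(C)C)c2ccc(Br)c(Br)c2c1-n1ccc2cc(Br)ccc21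
F6 | step 5 | methyl 4,5-dibromo-3-(2,3,5-tribromoindol-1-yl)-1-{[2-(trimethylsilyl)ethoxy]methyl}indole-2-carboxylate | COC(=O)c1n(COCC[Si](C)(C)C)c2ccc(Br)c(Br)c2c1-n1c(Br)c(Br)c2cc(Br)ccc21
F7 | step 3 | methyl (E)-3-(5-bromoindolin-1-yl)-2-(tert-butoxycarbonylamino)-3-(2,3-dibromophenyl)acrylate | COC(=O)/C(NC(=O)OC(C)(C)C)=C(/c1cccc(Br)c1Br)N1CCc2cc(Br)ccc21
F8 | step 7 | 4,5-dibromo-3-(2,3,5-tribromoindol-1-yl)-1H-indole | Brc1ccc2c(c1)c(Br)c(Br)n2-c1c[nH]c2ccc(Br)c(Br)c12
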